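**Retrosynthetic overview**

1. Numbering: pyrrole N4–C3–C2–C1–C9a; azepine C5–C9; cyclohexane C9–C10(Et)–C11(O)–C12; fused lactone C12–C13(Me)–C14(=O)–O–C11; side lactone C18(O)–C19–C20(Me)–C21(=O) on C3. The route rests on C11 being a carbonyl-level carbon between C10 and C12 while C12 sits on pyrrole C1, so a C11 acyl anion can close the cyclohexane onto a C12=C13 alkylidene malonate carried by C1.
2. Side lactone last: the C3 carboxyl carbon becomes C18 by Negishi acylation of the zinc reagent from methyl (R)-3-bromo-2-methylpropanoate (brings C20); CBS reduction sets C18; lactonisation.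
3. Fused lactone from the C11 ketone and the C12 malonate: hydride anti to the C10 and C12 groups, lactonisation, C13 methylation, decarboxylation with convex-face protonation.
4. Stetter precursor from pyrrole: azepine by iminium-catalysed closure of pyrrole C2 onto an N-tethered enal (C9); C10 by SAMP-hydrazone ethylation; a C3 benzyl ester blocks the free α-position and steers formylation to C1; Knoevenagel with dibenzyl malonate.
5. Ring order: pyrrole (bought), azepine (step 3), cyclohexanone (step 12), fused γ-lactone (step 13), side γ-lactone (step 17).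

Key step: step 12

Assumption: the (5S)-imidazolidinone of step 3 is taken to expose the same enal face as in intermolecular pyrrole alkylations (giving 9R); if it does not, the antipodal catalyst is the remedy. The triazolium of step 12 is defined as the enantiomer matched to the substrate bias.

**Route**

Step 1
Reactants: 1 1H-pyrrole; 2 6-bromohex-1-ene
Product: 3 1-(hex-5-en-1-yl)-1H-pyrrole
Conditions: KOH (powdered), DMSO, rt
Reagents that add atoms: none
Why: N-alkylation (SN2) of the potassium pyrrolide, which in DMSO reacts at nitrogen and not at carbon with a primary bromide.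

Step 2
Reactants: 3 1-(hex-5-en-1-yl)-1H-pyrrole; 4 (E)-but-2-enal
Product: 5 (2E)-7-(1H-pyrrol-1-yl)hept-2-enal
Conditions: 4 (5 equiv), second-generation Grubbs catalyst RuCl2(=CHPh)(H2IMes)(PCy3) (3 mol %), CH2Cl2, 40 °C
Reagents that add atoms: none
Why: Olefin cross-metathesis of a terminal alkene with excess crotonaldehyde should give the (E)-enal with loss of propene; the N-alkylpyrrole does not bind ruthenium.

Step 3
Reactants: 5 (2E)-7-(1H-pyrrol-1-yl)hept-2-enal
Product: 6 2-[(9R)-6,7,8,9-tetrahydro-5H-pyrrolo[1,2-a]azepin-9-yl]acetaldehyde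
Conditions: (5S)-5-benzyl-2,2,3-trimethylimidazolidin-4-one trifluoroacetate (20 mol %), THF/H2O 95:5, −30 °C, 0.05 M
Reagents that add atoms: none
Why: Iminium-catalysed intramolecular Friedel–Crafts-type Michael addition of pyrrole C2 to the enal β-carbon closes the seven-membered ring; the benzyl group of the catalyst shields one face of the (E)-iminium ion so that C9 should form as R, and because the two pyrrole α-positions are equivalent there is no regiochemical question.

Step 4
Reactants: 6 2-[(9R)-6,7,8,9-tetrahydro-5H-pyrrolo[1,2-a]azepin-9-yl]acetaldehyde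
Product: 7 SAMP hydrazone of 6
Conditions: SAMP (1.1 equiv), 4 Å molecular sieves, CH2Cl2, 0 °C to rt
Reagents that add atoms: (S)-1-amino-2-(methoxymethyl)pyrrolidine (SAMP), COC[C@@H]1CCCN1N
Why: Condensation of the aldehyde with the auxiliary hydrazine gives the (E)-hydrazone, which allows a reagent-controlled α-alkylation that the free aldehyde does not.

Step 5
Reactants: 7 SAMP hydrazone of 6
Product: 8 ethylated SAMP hydrazone (10R)
Conditions: LiN(i-Pr)2, THF, 0 °C; then EtI, −100 °C to rt
Reagents that add atoms: iodoethane, CCI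
Why: SAMP-hydrazone alkylation: the chelated lithium azaenolate is ethylated on the face away from the methoxymethyl arm, which should set C10 as R under auxiliary control, independent of C9.

Step 6
Reactants: 8 ethylated SAMP hydrazone (10R)
Product: 10 (2R)-2-[(9R)-6,7,8,9-tetrahydro-5H-pyrrolo[1,2-a]azepin-9-yl]butanal, via N-methylhydrazonium iodide 9 (not isolated)
Conditions: MeI (excess), 60 °C; evaporate; 1 M HCl/n-pentane (two-phase), rt
Reagents that add atoms: water, O
Why: N-methylation turns the hydrazone into a hydrazonium salt that hydrolyses in dilute acid without enolisation, so the aldehyde should be released with C10 intact and pass into the pentane layer, away from the acid.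

Step 7
Reactants: 10 (2R)-2-[(9R)-6,7,8,9-tetrahydro-5H-pyrrolo[1,2-a]azepin-9-yl]butanal
Product: 11 (9R)-9-[(1R)-1-(1,3-dioxolan-2-yl)propyl]-6,7,8,9-tetrahydro-5H-pyrrolo[1,2-a]azepine
Conditions: ethylene glycol (5 equiv), PPTS (10 mol %), benzene, reflux, Dean–Stark trap
Reagents that add atoms: ethylene glycol, OCCO
Why: Acetalisation with azeotropic removal of water masks the aldehyde for the electrophilic and basic steps that follow; the weak acid and the excess diol should neither enolise the α-branched aldehyde nor let it condense with the pyrrole.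

Step 8
Reactants: 11 (9R)-9-[(1R)-1-(1,3-dioxolan-2-yl)propyl]-6,7,8,9-tetrahydro-5H-pyrrolo[1,2-a]azepine
Product: 13 benzyl (9R)-9-[(1R)-1-(1,3-dioxolan-2-yl)propyl]-6,7,8,9-tetrahydro-5H-pyrrolo[1,2-a]azepine-3-carboxylate, via trichloromethyl ketone 12 (not isolated)
Conditions: Cl3CCOCl, 2,6-lutidine, CH2Cl2, 0 °C to rt; evaporate; BnOH, NaH (0.2 equiv), THF, 0 °C to rt
Reagents that add atoms: trichloroacetyl chloride, ClC(=O)C(Cl)(Cl)Cl; benzyl alcohol, OCc1ccccc1
Why: Uncatalysed Friedel–Crafts acylation at C3, the only free pyrrole α-position, followed by haloform-type displacement of CCl3 by benzyl oxide; the ester blocks C3, directs the next electrophile to C1, tempers the pyrrole, and its carbon later becomes C18.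

Step 9
Reactants: 13 benzyl (9R)-9-[(1R)-1-(1,3-dioxolan-2-yl)propyl]-6,7,8,9-tetrahydro-5H-pyrrolo[1,2-a]azepine-3-carboxylate
Product: 15 benzyl (9R)-9-[(1R)-1-(1,3-dioxolan-2-yl)propyl]-1-formyl-6,7,8,9-tetrahydro-5H-pyrrolo[1,2-a]azepine-3-carboxylate, via iminium chloride 14 (not isolated)
Conditions: POCl3, DMF, ClCH2CH2Cl, 0 to 60 °C; then aq. NaOAc, rt
Reagents that add atoms: N,N-dimethylformamide, CN(C)C=O; water, O
Why: Vilsmeier–Haack formylation: attack at C2 would place positive charge on the ester-bearing C3, so the chloroiminium ion should enter at C1, next to the alkyl-bearing C9a; the dioxolane should survive because the mixture is buffered by DMF and worked up with acetate.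

Step 10
Reactants: 15 benzyl (9R)-9-[(1R)-1-(1,3-dioxolan-2-yl)propyl]-1-formyl-6,7,8,9-tetrahydro-5H-pyrrolo[1,2-a]azepine-3-carboxylate; 16 dibenzyl malonate
Product: 17 dibenzyl 2-({(9R)-3-[(benzyloxy)carbonyl]-9-[(1R)-1-(1,3-dioxolan-2-yl)propyl]-6,7,8,9-tetrahydro-5H-pyrrolo[1,2-a]azepin-1-yl}methylidene)propanedioate
Conditions: piperidine (0.2 equiv), AcOH (0.2 equiv), toluene, reflux, Dean–Stark trap
Reagents that add atoms: none
Why: Knoevenagel condensation of the pyrrole aldehyde with the malonate, driven by removal of water, installs the C12=C13 acceptor; the C3 ester keeps the aldehyde electrophilic enough.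

Step 11
Reactants: 17 dibenzyl 2-({(9R)-3-[(benzyloxy)carbonyl]-9-[(1R)-1-(1,3-dioxolan-2-yl)propyl]-6,7,8,9-tetrahydro-5H-pyrrolo[1,2-a]azepin-1-yl}methylidene)propanedioate
Product: 18 dibenzyl 2-({(9R)-3-[(benzyloxy)carbonyl]-9-[(2R)-1-oxobutan-2-yl]-6,7,8,9-tetrahydro-5H-pyrrolo[1,2-a]azepin-1-yl}methylidene)propanedioate
Conditions: 1 M HCl, THF, rt
Reagents that add atoms: water, O
Why: Acid hydrolysis of the dioxolane; the alkylidene malonate, the benzyl esters and the ester-deactivated pyrrole are stable to dilute aqueous acid, and C10 is not enolised at room temperature.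

Step 12
Reactants: 18 dibenzyl 2-({(9R)-3-[(benzyloxy)carbonyl]-9-[(2R)-1-oxobutan-2-yl]-6,7,8,9-tetrahydro-5H-pyrrolo[1,2-a]azepin-1-yl}methylidene)propanedioate
Product: 19 tricyclic C11 ketone (9R,10R,12S) with the dibenzyl malonate on C12 and the benzyl ester on C3
Conditions: cis-2-(pentafluorophenyl)-5a,10b-dihydro-4H,6H-indeno[2,1-b][1,2,4]triazolo[4,3-d][1,4]oxazin-2-ium tetrafluoroborate (20 mol %; the enantiomer matched to 18), KN(SiMe3)2 (20 mol %), toluene, 25 °C
Reagents that add atoms: none
Why: The free carbene adds to the C11 aldehyde and a proton shift gives the hydroxy-enamine, an acyl-anion equivalent that attacks C12 of the alkylidene malonate; proton transfer to C13 and loss of the carbene release the C11 ketone (intramolecular Stetter reaction, the type known for aliphatic aldehydes with alkylidene malonate acceptors and for β-aryl acceptors). The cyclohexanone closes in a 6-exo-trig mode across the C9a–C1 edge of the pyrrole. C12 is set in a chair-like transition state in which C8 and the C10 ethyl group are pseudo-equatorial and the alkylidene malonate lies in the pyrrole plane with C13 turned toward C2–H, so the malonate should end equatorial and cis to the ethyl group (12S), and the chiral carbene is chosen to reinforce this substrate bias. The step needs the acyl anion to win over the C10 enolate, whose 5-exo Michael addition would give a cyclopentane; this is secured by using no more base than azolium salt, by the tertiary C10, and by the malonate together with the C3 ester, which keep C12 electrophilic despite conjugation to the pyrrole. C10 is not touched under these weakly basic conditions, and in the product its ethyl group already sits trans to C8, the more stable arrangement.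

Step 13
Reactants: 19 tricyclic C11 ketone (9R,10R,12S)
Product: 21 tetracyclic α-(benzyloxycarbonyl) γ-lactone (9R,10R,11R,12S; C13 unassigned) with the benzyl ester on C3, via hydroxy malonate 20 (not isolated)
Conditions: LiBH(s-Bu)3 (L-Selectride, 2.5 equiv), THF, −78 °C; AcOH; then PPTS (cat.), toluene, 60 °C
Reagents that add atoms: none
Why: Ketone reduction by a bulky hydride that approaches C11 from the face opposite to the cis-disposed C10 ethyl and C12 malonate groups should give the 11R alcohol cis to both, which closes the cis-fused γ-lactone by transesterification onto one malonate ester.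

Step 14
Reactants: 21 tetracyclic α-(benzyloxycarbonyl) γ-lactone
Product: 22 C13-methylated lactone ester (C13 quaternary and unassigned)
Conditions: K2CO3, MeI, DMF, rt
Reagents that add atoms: iodomethane, CI
Why: C-alkylation of the β-dicarbonyl enolate with iodomethane; the configuration of the quaternary C13 does not matter because its ester is removed in the next step.

Step 15
Reactants: 22 C13-methylated lactone ester
Product: 24 tetracyclic lactone C3-carboxylic acid (9R,10R,11R,12S,13S), via diacid 23 (not isolated)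
Conditions: H2 (1 atm), 10% Pd/C, EtOAc, rt; filter; toluene, 110 °C
Reagents that add atoms: none
Why: Hydrogenolysis of both benzyl esters, then thermal decarboxylation of the malonic-type half acid through its enol; the enol should be protonated at C13 from the convex face of the cis-fused bicycle (the face of H12), which leaves the methyl group on the concave face (13S), and the pyrrole-2-carboxylic acid does not decarboxylate at this temperature.

Step 16
Reactants: 24 tetracyclic lactone C3-carboxylic acid; 25 methyl (R)-3-bromo-2-methylpropanoate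
Product: 27 keto ester with the C3–C(=O)–CH2–CH(CH3)–CO2Me side chain (20S), via acid chloride 26 (not isolated)
Conditions: 1-chloro-N,N,2-trimethylprop-1-en-1-amine, CH2Cl2, 0 °C to rt; then BrZnCH2CH(CH3)CO2Me (from 25, Zn dust, LiCl, THF, 50 °C), Pd(PPh3)4 (5 mol %), THF, rt
Reagents that add atoms: none
Why: Neutral conversion of the acid into its chloride and Negishi acylation of the β-ester alkylzinc reagent should give the γ-keto ester with the former blocking carbon as C18; C20 comes unchanged from 25 because the stereocentre is not the zinc-bearing carbon.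

Step 17
Reactants: 27 keto ester (20S)
Product: 29 target CNP0232452.1, via hydroxy ester 28 (not isolated)
Conditions: (S)-2-methyl-CBS-oxazaborolidine (0.5 equiv), catecholborane, toluene, −78 to −40 °C; MeOH; then DBU (0.2 equiv), CH2Cl2, rt
Reagents that add atoms: none
Why: Corey–Bakshi–Shibata reduction: the (S)-oxazaborolidine distinguishes the large pyrrolyl group from the small CH2 group and should give the 18R carbinol, which under mild base closes onto the methyl ester to the trans (18R,20S) γ-lactone; the low temperature guards against ionisation of the pyrrolyl carbinol, and neither C20 nor C13 is enolised.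

**Compound list**

1 | 1H-pyrrole | c1cc[nH]c1 | starting material
2 | 6-bromohex-1-ene | C=CCCCCBr | starting material
3 | 1-(hex-5-en-1-yl)-1H-pyrrole | C=CCCCCn1cccc1 | intermediate
4 | (E)-but-2-enal (crotonaldehyde) | C/C=C/C=O | starting material
5 | (2E)-7-(1H-pyrrol-1-yl)hept-2-enal | O=C/C=C/CCCCn1cccc1 | intermediate
6 | 2-[(9R)-6,7,8,9-tetrahydro-5H-pyrrolo[1,2-a]azepin-9-yl]acetaldehyde | O=CC[C@H]1CCCCn2cccc21 | intermediate
7 | SAMP hydrazone of 6: (E)-N-[(2S)-2-(methoxymethyl)pyrrolidin-1-yl]-2-[(9R)-6,7,8,9-tetrahydro-5H-pyrrolo[1,2-a]azepin-9-yl]ethan-1-imine | COC[C@@H]1CCCN1/N=C/C[C@H]2CCCCn3cccc23 | intermediate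
8 | ethylated SAMP hydrazone: (E,2R)-N-[(2S)-2-(methoxymethyl)pyrrolidin-1-yl]-2-[(9R)-6,7,8,9-tetrahydro-5H-pyrrolo[1,2-a]azepin-9-yl]butan-1-imine | COC[C@@H]1CCCN1/N=C/[C@H](CC)[C@H]2CCCCn3cccc23 | intermediate
9 | N-methylhydrazonium iodide of 8 (methylated on the pyrrolidine nitrogen) | COC[C@@H]1CCC[N+]1(C)/N=C/[C@H](CC)[C@H]2CCCCn3cccc23.[I-] | intermediate (not isolated)
10 | (2R)-2-[(9R)-6,7,8,9-tetrahydro-5H-pyrrolo[1,2-a]azepin-9-yl]butanal | CC[C@@H](C=O)[C@H]1CCCCn2cccc21 | intermediate
11 | (9R)-9-[(1R)-1-(1,3-dioxolan-2-yl)propyl]-6,7,8,9-tetrahydro-5H-pyrrolo[1,2-a]azepine | CC[C@@H](C1OCCO1)[C@H]2CCCCn3cccc23 | intermediate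
12 | 2,2,2-trichloro-1-{(9R)-9-[(1R)-1-(1,3-dioxolan-2-yl)propyl]-6,7,8,9-tetrahydro-5H-pyrrolo[1,2-a]azepin-3-yl}ethan-1-one | CC[C@@H](C1OCCO1)[C@H]2CCCCn3c(C(=O)C(Cl)(Cl)Cl)ccc23 | intermediate (not isolated)
13 | benzyl (9R)-9-[(1R)-1-(1,3-dioxolan-2-yl)propyl]-6,7,8,9-tetrahydro-5H-pyrrolo[1,2-a]azepine-3-carboxylate | CC[C@@H](C1OCCO1)[C@H]2CCCCn3c(C(=O)OCc4ccccc4)ccc23 | intermediate
14 | N,N-dimethyliminium chloride at the C1 methine of 13 | CC[C@@H](C1OCCO1)[C@H]2CCCCn3c(C(=O)OCc4ccccc4)cc(C=[N+](C)C)c23.[Cl-] | intermediate (not isolated)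
15 | benzyl (9R)-9-[(1R)-1-(1,3-dioxolan-2-yl)propyl]-1-formyl-6,7,8,9-tetrahydro-5H-pyrrolo[1,2-a]azepine-3-carboxylate | CC[C@@H](C1OCCO1)[C@H]2CCCCn3c(C(=O)OCc4ccccc4)cc(C=O)c23 | intermediate
16 | dibenzyl propanedioate (dibenzyl malonate) | O=C(CC(=O)OCc1ccccc1)OCc1ccccc1 | starting material
17 | dibenzyl 2-({(9R)-3-[(benzyloxy)carbonyl]-9-[(1R)-1-(1,3-dioxolan-2-yl)propyl]-6,7,8,9-tetrahydro-5H-pyrrolo[1,2-a]azepin-1-yl}methylidene)propanedioate | CC[C@@H](C1OCCO1)[C@H]2CCCCn3c(C(=O)OCc4ccccc4)cc(C=C(C(=O)OCc4ccccc4)C(=O)OCc4ccccc4)c23 | intermediate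
18 | dibenzyl 2-({(9R)-3-[(benzyloxy)carbonyl]-9-[(2R)-1-oxobutan-2-yl]-6,7,8,9-tetrahydro-5H-pyrrolo[1,2-a]azepin-1-yl}methylidene)propanedioate (Stetter precursor) | CC[C@@H](C=O)[C@H]1CCCCn2c(C(=O)OCc3ccccc3)cc(C=C(C(=O)OCc3ccccc3)C(=O)OCc3ccccc3)c21 | intermediate
19 | tricyclic C11 ketone (9R,10R,12S): pyrrole fused to the azepine and to a cyclohexanone, ethyl on C10, CH(CO2Bn)2 on C12, CO2Bn on C3 | CC[C@H]1C(=O)[C@@H](C(C(=O)OCc2ccccc2)C(=O)OCc2ccccc2)c2cc(C(=O)OCc3ccccc3)n3c2[C@@H]1CCCC3 | intermediate
20 | (9R,10R,11R,12S)-C11 alcohol of 19, hydroxyl cis to the ethyl and malonate groups | CC[C@H]1[C@@H](O)[C@@H](C(C(=O)OCc2ccccc2)C(=O)OCc2ccccc2)c2cc(C(=O)OCc3ccccc3)n3c2[C@@H]1CCCC3 | intermediate (not isolated)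
21 | tetracyclic cis-fused γ-lactone (9R,10R,11R,12S) with CO2Bn on C13 (C13 unassigned) and CO2Bn on C3 | CC[C@H]1[C@H]2OC(=O)C(C(=O)OCc3ccccc3)[C@H]2c2cc(C(=O)OCc3ccccc3)n3c2[C@@H]1CCCC3 | intermediate
22 | C13-methyl derivative of 21 (C13 quaternary: CH3 and CO2Bn, unassigned) | CC[C@H]1[C@H]2OC(=O)C(C)(C(=O)OCc3ccccc3)[C@H]2c2cc(C(=O)OCc3ccccc3)n3c2[C@@H]1CCCC3 | intermediate
23 | diacid from 22 (CO2H on C13 and on C3) | CC[C@H]1[C@H]2OC(=O)C(C)(C(=O)O)[C@H]2c2cc(C(=O)O)n3c2[C@@H]1CCCC3 | intermediate (not isolated)
24 | tetracyclic lactone C3-carboxylic acid (9R,10R,11R,12S,13S) | CC[C@H]1[C@H]2OC(=O)[C@@H](C)[C@H]2c2cc(C(=O)O)n3c2[C@@H]1CCCC3 | intermediate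
25 | methyl (R)-3-bromo-2-methylpropanoate | BrC[C@H](C)C(=O)OC | starting material
26 | C3 acid chloride of 24 | CC[C@H]1[C@H]2OC(=O)[C@@H](C)[C@H]2c2cc(C(=O)Cl)n3c2[C@@H]1CCCC3 | intermediate (not isolated)
27 | methyl (2S)-2-methyl-4-oxo-4-(tetracyclic lactone-3-yl)butanoate (C18 ketone, 20S) | CC[C@H]1[C@H]2OC(=O)[C@@H](C)[C@H]2c2cc(C(=O)C[C@H](C)C(=O)OC)n3c2[C@@H]1CCCC3 | intermediate
28 | methyl (2S,4R)-4-hydroxy-2-methyl-4-(tetracyclic lactone-3-yl)butanoate (18R,20S) | CC[C@H]1[C@H]2OC(=O)[C@@H](C)[C@H]2c2cc([C@H](O)C[C@H](C)C(=O)OC)n3c2[C@@H]1CCCC3 | intermediate (not isolated)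
29 | CNP0232452.1 (9R,10R,11R,12S,13S,18R,20S) | CC[C@H]1[C@H]2OC(=O)[C@@H](C)[C@H]2c2cc([C@H]3C[C@H](C)C(=O)O3)n3c2[C@@H]1CCCC3 | target

**Step count and risks**

Total step count: 17. Longest linear sequence: 17 steps, from pyrrole 1; the zinc reagent from 25 is made in the flask in step 16.

Steps most likely to fail:

Step 12 (key ring closure). What may go wrong: slow carbene addition to the α-branched aldehyde, enolisation at C10 with 5-exo Michael closure, or attack on the wrong face of C12. Fallback (acyl radical in place of acyl anion, same C11–C12 bond): it sets out from aldehyde 18. Pinnick oxidation (NaClO2, NaH2PO4, 2-methylbut-2-ene, t-BuOH/H2O) should give the carboxylic acid F1. Diphenyl diselenide and tributylphosphine in CH2Cl2 should convert it into the Se-phenyl selenoester F2. Slow addition of Bu3SnH and AIBN in benzene at 80 °C should generate the C11 acyl radical, which closes 6-exo-trig onto C12 through the same chair-like arrangement. Hydrogen transfer to the malonyl radical gives ketone 19, where the route is rejoined before step 13.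

Step 17 (C18). What may go wrong: sluggish hydride transfer to the electron-rich acylpyrrole carbonyl with loss of face selectivity, or ionisation of the pyrrolyl carbinol borate with over-reduction and scrambling of C18. Fallback (enzymatic reduction in place of borane reduction): it sets out from keto ester 27, which is reduced with an (R)-selective ketoreductase (NADPH recycled with glucose and glucose dehydrogenase, pH 7 phosphate buffer with DMSO co-solvent, 30 °C). Under these neutral conditions the carbinol cannot ionise. The route is rejoined at hydroxy ester 28, which is lactonised with DBU as in step 17; no new compound arises.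

Step 15 (C13). What may go wrong: protonation of the lactone enol on both faces, or later equilibration of C13 toward the epimer with the methyl group on the convex face. Fallback (C13 set by hydrogenation of a methylene group in place of protonation): it sets out from lactone ester 21 and leaves out step 14. Hydrogenolysis (H2, 10% Pd/C, EtOAc) should give the diacid F3. Aqueous formaldehyde and diethylamine, then NaOAc/AcOH at 80 °C, should bring about the decarboxylative Mannich methylenation to the α-methylene lactone acid F4. Hydrogenation (H2, 10% Pd/C, EtOAc) should add hydrogen to the exocyclic alkene from the convex face and give acid 24, where the route is rejoined before step 16.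

Further compounds
F1 | step 12 | (2R)-2-{(9R)-3-[(benzyloxy)carbonyl]-1-[2,2-bis(benzyloxycarbonyl)ethenyl]-6,7,8,9-tetrahydro-5H-pyrrolo[1,2-a]azepin-9-yl}butanoic acid | CC[C@@H](C(=O)O)[C@H]1CCCCn2c(C(=O)OCc3ccccc3)cc(C=C(C(=O)OCc3ccccc3)C(=O)OCc3ccccc3)c21
F2 | step 12 | Se-phenyl selenoester of F1 | CC[C@@H](C(=O)[Se]c3ccccc3)[C@H]1CCCCn2c(C(=O)OCc3ccccc3)cc(C=C(C(=O)OCc3ccccc3)C(=O)OCc3ccccc3)c21
F0 | step 17 | none | none
F3 | step 15 | diacid from 21 (CO2H on C13 and on C3, C13 unassigned) | CC[C@H]1[C@H]2OC(=O)C(C(=O)O)[C@H]2c2cc(C(=O)O)n3c2[C@@H]1CCCC3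
F4 | step 15 | C13-methylene lactone C3-carboxylic acid | CC[C@H]1[C@H]2OC(=O)C(=C)[C@H]2c2cc(C(=O)O)n3c2[C@@H]1CCCC3
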